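Atom numbers are those of the target: C1 is the carboxyl carbon, C3 and C6 are the ring stereocentres, O2 is bonded to C3 and O1 to C6, and the chain runs from C7 to C22.

## Analysis of the target

Target 26 is a C22 carboxylic acid with a single ring, a 1,2-dioxane made of O1, O2, C3, C4, C5 and C6. C3 carries the CH2CO2H arm (C2, C1); C6 is a methyl peroxyketal carbon that also carries the chain C7–C22, in which three methylene groups lead to a C10≡C11 triple bond conjugated with an (E)-C12=C13 double bond and a nonyl tail. The two stereocentres, C3 (S) and C6 (R), stand 1,4 to each other across the ring, with the methoxy group cis to the C3 arm; in the chair this puts the C3 arm and the C6 chain equatorial and the methoxy group axial, where it profits from the anomeric effect of O1. That is the arrangement a reversible ketal exchange at C6 should favour, so C6 can be left to thermodynamics and only C3 needs absolute control. The O–O bond rules out hydrogenation, hydride reagents, stoichiometric phosphines and strongly reducing metals; the peroxyketal ionises under acid; the β-peroxy carbonyl unit can open under base (loss of O2 from C3 after enolisation, or Kornblum–DeLaMare fragmentation); and the enyne does not tolerate ozone, radical chains or hydrometalation. The hard part is C3, a secondary carbon bonded to peroxide oxygen in one configuration: methods that make such a C–OO centre enantioselectively are scarce, and every later step has to spare the peroxide. The plan rests on the double role of C3, which is a ring atom bonded to O2 and also the β-carbon of the C1 carbonyl group: if O1–O2 already links C6 to C3 in an open-chain β-peroxy acrylate, the ring bond C3–C4 is what conjugate addition of a C4 radical would form, and the carbonyl group can hold a chiral auxiliary that decides the face of C3.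

## Retrosynthetic reasoning

The first cut is the C11–C12 bond between alkyne and alkene, which splits 26 into the ring-bearing terminal alkyne 22 and the alkenyl iodide 25. The conjugated enyne would not survive the ozonolysis and the radical chain used to build the ring, so it has to come last. A Sonogashira coupling does this at room temperature with retention of the alkene geometry, and it has to leave the O–O bond alone. 25 goes back to the terminal alkyne 23 by hydrozirconation and iodination, which fixes the E geometry.

22 is unmasked from 21 (silyl cap on C11), and 21 from the acyl oxazolidinone 19 (auxiliary 12 on C1). No skeletal bond is cut here, but the order matters. The auxiliary is removed first so that the later fluoride and amine steps meet a carboxylate, whose C2 hydrogens are not acidic; ring opening by loss of O2 from C3 is then closed off.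

19 is the C6-equilibrated form of 18, in which C3 is defined and C6 is not. The C6–OMe bond is the one bond of the ring system that is reversible under acid, and the target has the arrangement that exchange should favour. Nothing is therefore spent on C6 earlier in the route.

The ring is opened at C3–C4, which gives the open-chain β-peroxy acrylimide 17 with a bromine atom on C4. Cutting C3–O2 instead leads to a peroxide conjugate addition with no obvious handle on the configuration of C3, and cutting O1–C6 requires a C3 hydroperoxide of defined configuration. Cutting C3–C4 keeps O1–O2 as a link made beforehand, turns ring closure into C–C bond formation at the β-carbon of an acyl group, and lets that acyl group carry the auxiliary 12 next to the new stereocentre. In the forward direction the C4 radical has to add 6-exo-trig to C3 faster than it attacks the peroxide oxygen O1, and from the face the auxiliary leaves open. For the face selection a diphenylmethyl group on the oxazolidinone is chosen, because a smaller benzyl group can turn away from the distant β-carbon. A chelating Lewis acid with non-nucleophilic counter-ions fixes the s-cis rotamer and activates the acceptor.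

17 is cut at O2–C3 into the hydroperoxy ketal 10 and the ynimide 16. The O–H bond of 10 is added across the triple bond under amine catalysis, which should give the E alkene and sets up the whole peroxide linkage in one step from two halves of similar size. The product is a vinylogous perester with a weak O–O bond and has to be made and used cold.

10 comes from the 1,1-disubstituted alkene 8. Ozonolysis in an alcohol solvent removes the methylene carbon and forms C6–O1 and C6–OMe in one operation through the carbonyl oxide 9. The bromide is the radical precursor because it passes through ozonolysis unchanged. C6 is formed without control, which the plan accepts.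

8 is the bromide of the homoallylic alcohol 7, and 7 is cut at C6–C7 into the alkenyl bromide 5 and the alkylborane 6, made in the flask from the enyne 4. A B-alkyl Suzuki–Miyaura coupling is preferred to alkylation of an allylic carbanion with a homopropargylic halide, which would invite elimination to a conjugated enyne. 4 is cut at C9–C10 into the silylalkyne 1 and allyl bromide 2. The triisopropylsilyl group shields C10≡C11 during hydroboration, ozonolysis and the radical step.

16 is cut at the N–C1 bond into the oxazolidinone 12 and the silyl-capped propiolic acid 11, by way of 15. The acylation (mixed anhydride 13, lithium salt 14) is run with the alkyne terminus capped, because amines and amide anions add to a free propiolate. The cap is then removed with buffered fluoride.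

## Alternatives that were turned down

Alternative 1: Both ring C–O bonds (C3–O2 and C6–O1) are cut at once, which leads back to the cyclohexadienol (1S)-2-[5-(triisopropylsilyl)pent-4-yn-1-yl]cyclohexa-2,4-dien-1-ol A2 and singlet oxygen.
- Forward step: a [4+2] addition across the diene termini, steered to the hydroxyl-bearing face, gives the bicyclic endoperoxide A1, whose bridgeheads are the future C6 and C3. The alkene bridge must then be saturated with diimide, and the hydroxylated two-carbon bridge cut between C6 and the carbinol carbon with methanol capture at C6, to release the methyl ketal and an arm that is oxidised to the acid.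
- For it: the O–O bond comes from the cheapest source, and both ring C–O bonds and both stereocentres are set in one pericyclic step within a rigid bicycle. It needs no auxiliary, and on that point it is stronger than the chosen route.
- Against it: A2 is an arene hydrate that loses water and aromatises with traces of acid, and no short route gives it as a single enantiomer. Ene reactions at its allylic positions compete with the cycloaddition. The C–C scission next to a peroxide bridgehead has no good precedent and still leaves C6 to be equilibrated. At least four operations follow the key step.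
- Comparison: the chosen route reaches its key precursor from simple open-chain pieces, keeps C1 at the acid oxidation level throughout and has one uncertain stage; here both the substrate and the fragmentation after the cycloaddition are uncertain.

Alternative 2: Three bonds are cut (C4–C5, C3–O2 and O1–C6), which leads to 1-bromohept-6-yn-2-one A4, methyl but-3-enoate A5 and dioxygen.
- Forward step: the α-keto radical from A4 adds to the terminal alkene of A5, the C3 radical traps dioxygen, and after hydrogen transfer the hydroperoxide closes on the ketone to give the cyclic hemiperketal A3, which acidic methanol would turn into the methyl ketal.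
- For it: step economy, where it is clearly stronger than the chosen route. Ring, O–O bond and ester arm arise in one step from trivial components, C1 has the right oxidation level, and C6 is again thermodynamic.
- Against it: A3 is racemic and nothing in the cascade can control C3, so a single enantiomer would need a late resolution. Cascades of this kind are established for 1,3-dicarbonyl radicals, less so for a simple bromoketone. The doubly activated allylic hydrogens of A5 invite hydrogen abstraction and isomerisation, and the free terminal alkyne of A4 is itself a radical acceptor.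
- Comparison: the chosen route is longer but offers what this one lacks, an auxiliary next to C3 that both directs the ring closure and makes any stereochemical error a separable diastereomer.

Alternative 3: Only O1–C6 is cut, which gives the open-chain C3 hydroperoxide with a C6 dimethyl ketal, A7.
- Forward step: mild acid in methanol lets the hydroperoxide displace one methoxy group to give the 1,2-dioxane A6 with the complete chain. The silyl ether is then removed and the primary alcohol oxidised in two stages to the acid.
- For it: the ring closure is the best-precedented of the four (thermodynamic six-membered peroxyketalisation with anomeric control of C6), so on reliability of ring closure it is stronger than the chosen route. The enyne is already in place, so the endgame needs no metal-catalysed coupling.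
- Against it: the real problem moves into the precursor. A secondary hydroperoxide of defined configuration at C3 has to be made by displacement at a secondary carbon with a peroxide nucleophile, which is low-yielding, competes with elimination and presupposes an enantioselective alcohol synthesis. The enyne must survive that, and three further steps (desilylation, two oxidations) follow in the presence of the O–O bond.
- Comparison: the chosen strategy makes C3 by C–C bond formation under auxiliary control, takes the O–O bond from ozonolysis and has C1 at the acid level from the start; the price is a key step without precedent.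

Key step: step 8

Assumption: C6 is formed without control in step 4, so 10, 17 and 18 are drawn with C6 undefined (both epimers carried together) and C6 is set in step 9; 5, 11, 12 and 23 are taken to be purchasable.

## Route

Step 1
Reactants: 1 ethynyltriisopropylsilane; 2 allyl bromide
Product: 4 triisopropyl(pent-4-en-1-yn-1-yl)silane, via alkynylmagnesium bromide 3 (not isolated)
Conditions: EtMgBr, THF, 50 °C; then CuBr·SMe2 (5 mol %), 2, 0 °C → rt
Reagents that add atoms: none
Why: Copper-catalysed allylation of an alkynylmagnesium halide is a standard route to 1,4-enynes and forms C9–C10. The bulky silyl group is inert here and later shields the triple bond from borane, ozone and silyl radicals.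

Step 2
Reactants: 4 triisopropyl(pent-4-en-1-yn-1-yl)silane; 5 3-bromobut-3-en-1-ol
Product: 7 3-methylidene-8-(triisopropylsilyl)oct-7-yn-1-ol, via B-alkyl-9-BBN 6 (not isolated)
Conditions: 9-BBN, THF, 0 °C → rt; then 3 M aq. K3PO4, 5, PdCl2(dppf) (3 mol %), DMF, rt
Reagents that add atoms: none
Why: 9-BBN should add only to the terminal alkene (anti-Markovnikov) and leave the hindered silylalkyne alone. The primary alkylborane then undergoes B-alkyl Suzuki–Miyaura coupling with the 2-bromoalkene, which tolerates the free hydroxyl group and forms C6–C7 without exposing a homopropargylic halide to a strong base.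

Step 3
Reactants: 7 3-methylidene-8-(triisopropylsilyl)oct-7-yn-1-ol
Product: 8 (8-bromo-6-methylideneoct-1-yn-1-yl)triisopropylsilane
Conditions: CBr4, PPh3, CH2Cl2, 0 °C
Reagents that add atoms: carbon tetrabromide BrC(Br)(Br)Br
Why: Appel reaction of a primary alcohol under neutral conditions; the alkene and the silylalkyne are not affected. The bromide is the halide that survives ozone and is still abstracted readily by silyl radicals.

Step 4
Reactants: 8 (8-bromo-6-methylideneoct-1-yn-1-yl)triisopropylsilane
Product: 10 rac-(8-bromo-6-hydroperoxy-6-methoxyoct-1-yn-1-yl)triisopropylsilane, via carbonyl oxide 9 (not isolated)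
Conditions: O3, CH2Cl2/MeOH (1:1), −78 °C, Sudan Red 7B end point; N2 purge; concentrated below 25 °C, no reductant
Reagents that add atoms: ozone O=[O+][O-]; methanol CO
Why: Ozone reacts with the electron-rich 1,1-disubstituted alkene far faster than with the hindered silylalkyne or the C–Br bond, and the primary ozonide fragments towards the more substituted carbonyl oxide 9, which methanol traps as the hydroperoxy ketal (Criegee mechanism). C6 is formed as both enantiomers, which is acceptable because it is equilibrated in step 9.

Step 5
Reactants: 11 3-(trimethylsilyl)prop-2-ynoic acid; 12 (4S)-4-(diphenylmethyl)-1,3-oxazolidin-2-one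
Product: 15 (4S)-4-(diphenylmethyl)-3-[3-(trimethylsilyl)prop-2-ynoyl]-1,3-oxazolidin-2-one, via mixed pivalic anhydride 13 (not isolated), via lithiated oxazolidinone 14 (not isolated)
Conditions: 11, PivCl, Et3N, THF, −20 °C; 12, n-BuLi, THF, −78 °C; combined, −78 → 0 °C; aq. NH4Cl
Reagents that add atoms: none
Why: N-Acylation of a lithiated oxazolidinone with a mixed pivalic anhydride. The trimethylsilyl cap keeps triethylamine and the oxazolidinone anion from adding to the triple bond, which is the usual failure of an unprotected propiolate.

Step 6
Reactants: 15 (4S)-4-(diphenylmethyl)-3-[3-(trimethylsilyl)prop-2-ynoyl]-1,3-oxazolidin-2-one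
Product: 16 (4S)-4-(diphenylmethyl)-3-(prop-2-ynoyl)-1,3-oxazolidin-2-one
Conditions: TBAF, AcOH, THF, −78 °C
Reagents that add atoms: none
Why: Alkynylsilanes conjugated with a carbonyl group are desilylated by fluoride within minutes at low temperature. Acetic acid buffers the alkynyl anion and the basic fluoride so that neither the imide nor the new terminal ynimide is attacked.

Step 7
Reactants: 10 rac-(8-bromo-6-hydroperoxy-6-methoxyoct-1-yn-1-yl)triisopropylsilane; 16 (4S)-4-(diphenylmethyl)-3-(prop-2-ynoyl)-1,3-oxazolidin-2-one
Product: 17 (4S)-3-[(2E)-3-{[1-bromo-3-methoxy-8-(triisopropylsilyl)oct-7-yn-3-yl]peroxy}prop-2-enoyl]-4-(diphenylmethyl)-1,3-oxazolidin-2-one (both C6 epimers)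
Conditions: DABCO (10 mol %), CH2Cl2, −40 °C; cold silica plug; solution kept below −20 °C and used at once
Reagents that add atoms: none
Why: Proposed new method: a tertiary amine adds reversibly to the ynimide, the β-ammonium enolate deprotonates the hydroperoxide (pKa near 12) and the peroxy anion replaces the amine at C3 by addition–elimination, the path by which alcohols and propiolates give (E)-β-alkoxyacrylates; the closest known reaction types are that amine-catalysed oxa-Michael addition to propiolates and the base-mediated conjugate addition of hydroperoxides to enones and enoates, neither of which can be pointed to for a hydroperoxide adding to an alkyne acceptor. The E geometry is the thermodynamic outcome of the addition–elimination. Because the product is a vinylogous perester with a weak O–O bond it is formed and kept cold and used at once, and the low temperature and low amine loading also hold back displacement of the bromide by the peroxy anion.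

Step 8
Reactants: 17 (4S)-3-[(2E)-3-{[1-bromo-3-methoxy-8-(triisopropylsilyl)oct-7-yn-3-yl]peroxy}prop-2-enoyl]-4-(diphenylmethyl)-1,3-oxazolidin-2-one (both C6 epimers)
Product: 18 (4S)-4-(diphenylmethyl)-3-({(3S)-6-methoxy-6-[5-(triisopropylsilyl)pent-4-yn-1-yl]-1,2-dioxan-3-yl}acetyl)-1,3-oxazolidin-2-one (both C6 epimers)
Conditions: Yb(OTf)3 (1.5 equiv), CH2Cl2/THF (4:1), −78 °C; (Me3Si)3SiH (2 equiv), Et3B (hexane)/air, −78 °C, 0.01 M
Reagents that add atoms: none
Why: Proposed new method: the silyl radical abstracts bromine from C4 (Et3B/air initiation at −78 °C), the nucleophilic primary radical adds to C3 of the Lewis-acid-bound, electron-poor β-peroxy acrylimide, and the resulting C2 radical, electrophilic while bound to Yb, takes hydrogen from the silane, which carries the chain. The ring closes 6-exo-trig through a chair-like transition state in which O1–O2 is part of the tether (C4, C5, C6, O1, O2, C3), giving the 1,2-dioxane. The closest known reaction types are 6-exo radical cyclisations onto β-alkoxyacrylates, which give cis-2,6-disubstituted oxanes, and Lewis-acid-chelated radical conjugate additions to N-enoyl oxazolidinones; neither is known with a peroxide in the tether. C3 is the new stereocentre: in the chelate both imide carbonyl groups bind Yb, the enoyl unit is s-cis, and one phenyl ring of the (4S)-diphenylmethyl group covers the face of C3 that would lead to (3R), so the ketal carbon swings to the open face and C4 bonds from there to give (3S) for either C6 epimer. The selectivity the step needs most is chemoselectivity: cyclisation must beat intramolecular homolytic substitution of the C4 radical at O1 (oxetane formation with loss of a stabilised oxygen-centred radical), and the C2 radical must be reduced before it attacks O2 (epoxide formation). Working for the cyclisation are the geminal substitution at C6, the polarity match between a nucleophilic radical and an acceptor whose LUMO is lowered by chelation, the low temperature, and a silane that is a slow donor towards the alkyl radical but a polarity-matched donor towards the electrophilic C2 radical. A triflate Lewis acid is used so that no nucleophilic halide sits next to the weak O–O bond, and any (3R) diastereomer is separable because of the auxiliary.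

Step 9
Reactants: 18 (4S)-4-(diphenylmethyl)-3-({(3S)-6-methoxy-6-[5-(triisopropylsilyl)pent-4-yn-1-yl]-1,2-dioxan-3-yl}acetyl)-1,3-oxazolidin-2-one (both C6 epimers)
Product: 19 (4S)-4-(diphenylmethyl)-3-({(3S,6R)-6-methoxy-6-[5-(triisopropylsilyl)pent-4-yn-1-yl]-1,2-dioxan-3-yl}acetyl)-1,3-oxazolidin-2-one
Conditions: CSA (10 mol %), MeOH/CH2Cl2 (1:1), 0 °C → rt; NaHCO3; chromatography
Reagents that add atoms: methanol CO
Why: Acid ionises the methoxy peroxyketal (loss of methanol to the ring peroxycarbenium ion, or reversible opening to the open-chain ketal hydroperoxide) and methanol returns; the equilibrium should favour the chair with the methoxy group axial (anomeric effect of O1) and both carbon substituents equatorial, which is the (6R) epimer. C3 is untouched because the C3–O2 bond is never broken, and the acyl oxazolidinone is stable to catalytic acid.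

Step 10
Reactants: 19 (4S)-4-(diphenylmethyl)-3-({(3S,6R)-6-methoxy-6-[5-(triisopropylsilyl)pent-4-yn-1-yl]-1,2-dioxan-3-yl}acetyl)-1,3-oxazolidin-2-one
Product: 21 2-{(3S,6R)-6-methoxy-6-[5-(triisopropylsilyl)pent-4-yn-1-yl]-1,2-dioxan-3-yl}acetic acid, via peroxy acid 20 (not isolated)
Conditions: LiOH, 30% H2O2, THF/H2O (3:1), 0 °C; then 1 M HCl to pH 3–4 at 0 °C, extraction (no reductive quench)
Reagents that add atoms: hydrogen peroxide OO
Why: Hydroperoxide anion attacks the exocyclic imide carbonyl selectively (Evans cleavage), the peracid 20 is reduced by the excess H2O2, and the auxiliary 12 is recovered. LiOOH is too weak a base to enolise the imide, so loss of O2 from C3 should not compete at 0 °C, and the ring O–O bond meets no reductant.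

Step 11
Reactants: 21 2-{(3S,6R)-6-methoxy-6-[5-(triisopropylsilyl)pent-4-yn-1-yl]-1,2-dioxan-3-yl}acetic acid
Product: 22 2-[(3S,6R)-6-methoxy-6-(pent-4-yn-1-yl)-1,2-dioxan-3-yl]acetic acid
Conditions: TBAF (3 equiv), THF, 0 °C → rt; dil. HCl to pH 3–4
Reagents that add atoms: none
Why: Fluoride cleaves the C(sp)–Si bond. The substrate is present as its carboxylate, so C2 is not acidic and the β-peroxy unit cannot open by elimination; dialkyl peroxyketals are inert to fluoride.

Step 12
Reactants: 23 undec-1-yne
Product: 25 (1E)-1-iodoundec-1-ene, via alkenylzirconocene chloride 24 (not isolated)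
Conditions: Cp2Zr(H)Cl, CH2Cl2, rt; I2, 0 °C
Reagents that add atoms: iodine II
Why: Hydrozirconation of a terminal alkyne is syn and places zirconium on the terminal carbon; iodinolysis of the C–Zr bond proceeds with retention, so only the (E)-iodide should form.

Step 13
Reactants: 22 2-[(3S,6R)-6-methoxy-6-(pent-4-yn-1-yl)-1,2-dioxan-3-yl]acetic acid; 25 (1E)-1-iodoundec-1-ene
Product: 26 2-{(3S,6R)-6-[(6E)-hexadec-6-en-4-yn-1-yl]-6-methoxy-1,2-dioxan-3-yl}acetic acid
Conditions: PdCl2(PPh3)2 (5 mol %), CuI (10 mol %), Et3N, THF, rt, degassed; dil. HCl work-up
Reagents that add atoms: none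
Why: Sonogashira coupling of a terminal alkyne with an alkenyl iodide at room temperature forms C11–C12 with retention of the E geometry. The acid is carried as its ammonium carboxylate, and the hindered dialkyl peroxyketal should survive the catalytic amounts of zerovalent palladium and phosphine.

## Compound list

1 | ethynyltri(propan-2-yl)silane (triisopropylsilylacetylene) | C#C[Si](C(C)C)(C(C)C)C(C)C | starting material
2 | 3-bromoprop-1-ene (allyl bromide) | C=CCBr | starting material
3 | bromo[(triisopropylsilyl)ethynyl]magnesium | CC(C)[Si](C#C[Mg]Br)(C(C)C)C(C)C | intermediate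
4 | triisopropyl(pent-4-en-1-yn-1-yl)silane | C=CCC#C[Si](C(C)C)(C(C)C)C(C)C | intermediate
5 | 3-bromobut-3-en-1-ol | C=C(Br)CCO | starting material
6 | 9-[5-(triisopropylsilyl)pent-4-yn-1-yl]-9-borabicyclo[3.3.1]nonane | CC(C)[Si](C#CCCCB1C2CCCC1CCC2)(C(C)C)C(C)C | intermediate
7 | 3-methylidene-8-(triisopropylsilyl)oct-7-yn-1-ol | OCCC(=C)CCCC#C[Si](C(C)C)(C(C)C)C(C)C | intermediate
8 | (8-bromo-6-methylideneoct-1-yn-1-yl)triisopropylsilane | BrCCC(=C)CCCC#C[Si](C(C)C)(C(C)C)C(C)C | intermediate
9 | carbonyl oxide of 1-bromo-8-(triisopropylsilyl)oct-7-yn-3-one (zwitterion at C6) | CC(C)[Si](C#CCCCC(CCBr)=[O+][O-])(C(C)C)C(C)C | intermediate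
10 | rac-(8-bromo-6-hydroperoxy-6-methoxyoct-1-yn-1-yl)triisopropylsilane | BrCCC(OC)(OO)CCCC#C[Si](C(C)C)(C(C)C)C(C)C | intermediate
11 | 3-(trimethylsilyl)prop-2-ynoic acid | C[Si](C)(C)C#CC(=O)O | starting material
12 | (4S)-4-(diphenylmethyl)-1,3-oxazolidin-2-one | O=C1N[C@@H](C(c2ccccc2)c2ccccc2)CO1 | starting material
13 | 2,2-dimethylpropanoic 3-(trimethylsilyl)prop-2-ynoic anhydride | C[Si](C)(C)C#CC(=O)OC(=O)C(C)(C)C | intermediate
14 | N-lithio salt of (4S)-4-(diphenylmethyl)-1,3-oxazolidin-2-one | [Li+].O=C1[N-][C@@H](C(c2ccccc2)c2ccccc2)CO1 | intermediate
15 | (4S)-4-(diphenylmethyl)-3-[3-(trimethylsilyl)prop-2-ynoyl]-1,3-oxazolidin-2-one | C[Si](C)(C)C#CC(=O)N1[C@@H](C(c2ccccc2)c2ccccc2)COC1=O | intermediate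
16 | (4S)-4-(diphenylmethyl)-3-(prop-2-ynoyl)-1,3-oxazolidin-2-one | C#CC(=O)N1[C@@H](C(c2ccccc2)c2ccccc2)COC1=O | intermediate
17 | (4S)-3-[(2E)-3-{[1-bromo-3-methoxy-8-(triisopropylsilyl)oct-7-yn-3-yl]peroxy}prop-2-enoyl]-4-(diphenylmethyl)-1,3-oxazolidin-2-one, both C6 epimers | BrCCC(OC)(CCCC#C[Si](C(C)C)(C(C)C)C(C)C)OO/C=C/C(=O)N1[C@@H](C(c2ccccc2)c2ccccc2)COC1=O | intermediate
18 | (4S)-4-(diphenylmethyl)-3-({(3S)-6-methoxy-6-[5-(triisopropylsilyl)pent-4-yn-1-yl]-1,2-dioxan-3-yl}acetyl)-1,3-oxazolidin-2-one, both C6 epimers | CC(C)[Si](C#CCCCC1(OC)CC[C@@H](CC(=O)N2[C@@H](C(c3ccccc3)c3ccccc3)COC2=O)OO1)(C(C)C)C(C)C | intermediate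
19 | (4S)-4-(diphenylmethyl)-3-({(3S,6R)-6-methoxy-6-[5-(triisopropylsilyl)pent-4-yn-1-yl]-1,2-dioxan-3-yl}acetyl)-1,3-oxazolidin-2-one | CC(C)[Si](C#CCCC[C@]1(OC)CC[C@@H](CC(=O)N2[C@@H](C(c3ccccc3)c3ccccc3)COC2=O)OO1)(C(C)C)C(C)C | intermediate
20 | 2-{(3S,6R)-6-methoxy-6-[5-(triisopropylsilyl)pent-4-yn-1-yl]-1,2-dioxan-3-yl}ethaneperoxoic acid | CC(C)[Si](C#CCCC[C@]1(OC)CC[C@@H](CC(=O)OO)OO1)(C(C)C)C(C)C | intermediate
21 | 2-{(3S,6R)-6-methoxy-6-[5-(triisopropylsilyl)pent-4-yn-1-yl]-1,2-dioxan-3-yl}acetic acid | CC(C)[Si](C#CCCC[C@]1(OC)CC[C@@H](CC(=O)O)OO1)(C(C)C)C(C)C | intermediate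
22 | 2-[(3S,6R)-6-methoxy-6-(pent-4-yn-1-yl)-1,2-dioxan-3-yl]acetic acid | C#CCCC[C@]1(OC)CC[C@@H](CC(=O)O)OO1 | intermediate
23 | undec-1-yne | C#CCCCCCCCCC | starting material
24 | chlorobis(cyclopentadienyl)[(1E)-undec-1-en-1-yl]zirconium | CCCCCCCCC/C=C/[Zr](Cl)(C1C=CC=C1)C1C=CC=C1 | intermediate
25 | (1E)-1-iodoundec-1-ene | CCCCCCCCC/C=C/I | intermediate
26 | 2-{(3S,6R)-6-[(6E)-hexadec-6-en-4-yn-1-yl]-6-methoxy-1,2-dioxan-3-yl}acetic acid | CCCCCCCCC/C=C/C#CCCC[C@]1(OC)CC[C@@H](CC(=O)O)OO1 | target

## Step count and least certain steps

Total step count: 13. Longest linear sequence: 10 steps (steps 1, 2, 3, 4, 7, 8, 9, 10, 11 and 13); steps 5 and 6 and step 12 are side branches.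

**Step 8 (key step, new method).** The most likely failure is that the C4 radical does not reach C3. Intramolecular homolytic substitution at O1 with scission of the weak O–O bond, attack of the chain-carrying silyl radical on the peroxide, or reduction of the C4 radical before ring closure can each take over. After ring closure, the C2 radical can cleave the new ring by attacking O2. A lesser risk is weak facial bias for one of the two C6 epimers. The fallback gives up the C3–C4 closure for the known closure at C3–O2. It sets out from bromide 8 and returns at 18.
- 8 is converted into its Grignard reagent and formylated (Mg, THF; DMF) to 4-methylidene-9-(triisopropylsilyl)non-8-ynal F1.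
- Horner–Wadsworth–Emmons reaction (LiCl, iPr2NEt, MeCN) with the phosphonate imide (4S)-3-[(diethoxyphosphoryl)acetyl]-4-(diphenylmethyl)-1,3-oxazolidin-2-one F2, made by acylating 12 with diethylphosphonoacetic acid (DCC, cat. DMAP), gives the (E)-enimide (4S)-4-(diphenylmethyl)-3-[(2E)-6-methylidene-11-(triisopropylsilyl)undec-2-en-10-ynoyl]-1,3-oxazolidin-2-one F3.
- Ozonolysis in CH2Cl2/MeOH at −78 °C, which should touch only the electron-rich 1,1-disubstituted alkene, gives the hydroperoxy ketal (4S)-4-(diphenylmethyl)-3-[(2E)-6-hydroperoxy-6-methoxy-11-(triisopropylsilyl)undec-2-en-10-ynoyl]-1,3-oxazolidin-2-one F4.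
- Et2NH in CF3CH2OH closes the ring by 6-exo-trig conjugate addition of the hydroperoxide to give 18 together with its (3R) epimers F5. These are diastereomers because of the auxiliary and are removed by chromatography, best after step 9.
- In this fallback the auxiliary serves as a resolving handle, not as a directing group.

**Step 7 (new method).** The union may fail through amine-initiated oligomerisation of 16, through ring closure of the peroxy anion onto the bromide of 10, or through thermal O–O homolysis of the vinylogous perester during handling. The fallback replaces alkyne addition by nucleophilic vinylic substitution, a type established for β-chlorovinyl carbonyl compounds with oxygen nucleophiles, hydroperoxide anions included. It sets out from 12 and 10 and returns at 17.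
- (E)-3-chloroacrylic acid is attached to 12 as in step 5 to give (4S)-3-[(2E)-3-chloroprop-2-enoyl]-4-(diphenylmethyl)-1,3-oxazolidin-2-one F6.
- 10 displaces chloride from F6 by addition–elimination (iPr2NEt, CH2Cl2, −30 °C) with retention of the E geometry, without a nucleophilic amine and without an ynimide.
- If the trouble is the lability of 17 itself, the fallback under step 8 removes both steps.

**Step 9.** Equilibration may stall, or the open-chain ketal hydroperoxide may accumulate under protic acid. The fallback replaces thermodynamic exchange by kinetic capture of the ring peroxycarbenium ion. It sets out from 18 and returns at 19 with no new compound: TMSOTf and MeOSiMe3 in CH2Cl2 at −78 °C ionise C6 irreversibly under aprotic conditions, and the methoxy group adds axially under stereoelectronic control.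

**Step 10.** Ring opening by base-induced loss of O2 from C3, or attack at the endocyclic carbonyl, may compete with the desired cleavage. The fallback avoids base altogether. It sets out from 19 and returns at 21.
- Yb(OTf)3-catalysed methanolysis of the chelating imide gives methyl 2-{(3S,6R)-6-methoxy-6-[5-(triisopropylsilyl)pent-4-yn-1-yl]-1,2-dioxan-3-yl}acetate F7 and releases 12. The acidic methanol is the same medium that equilibrates C6.
- The ester is hydrolysed at pH 7 with pig liver esterase.

**Step 13.** The carboxylate may bind copper and slow the coupling, which prolongs exposure of the O–O bond to phosphine and zerovalent palladium and favours alkyne homocoupling. The fallback moves the coupling to the imide stage, where no free acid is present. It sets out from 19 and returns at 26.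
- Buffered desilylation (TBAF, AcOH, THF) gives (4S)-4-(diphenylmethyl)-3-({(3S,6R)-6-methoxy-6-(pent-4-yn-1-yl)-1,2-dioxan-3-yl}acetyl)-1,3-oxazolidin-2-one F8.
- Sonogashira coupling with 25 (PdCl2(PPh3)2, CuI, Et3N, THF) gives (4S)-4-(diphenylmethyl)-3-({(3S,6R)-6-[(6E)-hexadec-6-en-4-yn-1-yl]-6-methoxy-1,2-dioxan-3-yl}acetyl)-1,3-oxazolidin-2-one F9.
- LiOH/H2O2 cleavage as in step 10 then gives 26 directly.

## Further compounds

F1 | step 8 | 4-methylidene-9-(triisopropylsilyl)non-8-ynal | O=CCCC(=C)CCCC#C[Si](C(C)C)(C(C)C)C(C)C
F2 | step 8 | (4S)-3-[(diethoxyphosphoryl)acetyl]-4-(diphenylmethyl)-1,3-oxazolidin-2-one | CCOP(=O)(OCC)CC(=O)N1[C@@H](C(c2ccccc2)c2ccccc2)COC1=O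
F3 | step 8 | (4S)-4-(diphenylmethyl)-3-[(2E)-6-methylidene-11-(triisopropylsilyl)undec-2-en-10-ynoyl]-1,3-oxazolidin-2-one | C=C(CC/C=C/C(=O)N1[C@@H](C(c2ccccc2)c2ccccc2)COC1=O)CCCC#C[Si](C(C)C)(C(C)C)C(C)C
F4 | step 8 | (4S)-4-(diphenylmethyl)-3-[(2E)-6-hydroperoxy-6-methoxy-11-(triisopropylsilyl)undec-2-en-10-ynoyl]-1,3-oxazolidin-2-one, both C6 epimers | OOC(OC)(CC/C=C/C(=O)N1[C@@H](C(c2ccccc2)c2ccccc2)COC1=O)CCCC#C[Si](C(C)C)(C(C)C)C(C)C
F5 | step 8 | (4S)-4-(diphenylmethyl)-3-({(3R)-6-methoxy-6-[5-(triisopropylsilyl)pent-4-yn-1-yl]-1,2-dioxan-3-yl}acetyl)-1,3-oxazolidin-2-one, both C6 epimers | CC(C)[Si](C#CCCCC1(OC)CC[C@H](CC(=O)N2[C@@H](C(c3ccccc3)c3ccccc3)COC2=O)OO1)(C(C)C)C(C)C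
F6 | step 7 | (4S)-3-[(2E)-3-chloroprop-2-enoyl]-4-(diphenylmethyl)-1,3-oxazolidin-2-one | Cl/C=C/C(=O)N1[C@@H](C(c2ccccc2)c2ccccc2)COC1=O
F0 | step 9 | none | none
F7 | step 10 | methyl 2-{(3S,6R)-6-methoxy-6-[5-(triisopropylsilyl)pent-4-yn-1-yl]-1,2-dioxan-3-yl}acetate | CC(C)[Si](C#CCCC[C@]1(OC)CC[C@@H](CC(=O)OC)OO1)(C(C)C)C(C)C
F8 | step 13 | (4S)-4-(diphenylmethyl)-3-({(3S,6R)-6-methoxy-6-(pent-4-yn-1-yl)-1,2-dioxan-3-yl}acetyl)-1,3-oxazolidin-2-one | C#CCCC[C@]1(OC)CC[C@@H](CC(=O)N2[C@@H](C(c3ccccc3)c3ccccc3)COC2=O)OO1
F9 | step 13 | (4S)-4-(diphenylmethyl)-3-({(3S,6R)-6-[(6E)-hexadec-6-en-4-yn-1-yl]-6-methoxy-1,2-dioxan-3-yl}acetyl)-1,3-oxazolidin-2-one | CCCCCCCCC/C=C/C#CCCC[C@]1(OC)CC[C@@H](CC(=O)N2[C@@H](C(c3ccccc3)c3ccccc3)COC2=O)OO1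
A1 | alternative 1 | 1-[5-(triisopropylsilyl)pent-4-yn-1-yl]-2,3-dioxabicyclo[2.2.2]oct-5-en-7-ol, hydroxyl syn to the O–O bridge, bridgeheads configured as C6 and C3 of the target | CC(C)[Si](C#CCCC[C@]1([C@@H](O)C2)C=C[C@@H]2OO1)(C(C)C)C(C)C
A2 | alternative 1 | (1S)-2-[5-(triisopropylsilyl)pent-4-yn-1-yl]cyclohexa-2,4-dien-1-ol | CC(C)[Si](C#CCCCC1=CC=CC[C@@H]1O)(C(C)C)C(C)C
A3 | alternative 2 | methyl 2-[6-hydroxy-6-(pent-4-yn-1-yl)-1,2-dioxan-3-yl]acetate, (3S,6R) enantiomer drawn, formed as the racemate | C#CCCC[C@]1(O)CC[C@@H](CC(=O)OC)OO1
A4 | alternative 2 | 1-bromohept-6-yn-2-one | BrCC(=O)CCCC#C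
A5 | alternative 2 | methyl but-3-enoate | C=CCC(=O)OC
A6 | alternative 3 | tert-butyl{2-[(3S,6R)-6-[(6E)-hexadec-6-en-4-yn-1-yl]-6-methoxy-1,2-dioxan-3-yl]ethoxy}diphenylsilane | CCCCCCCCC/C=C/C#CCCC[C@]1(OC)CC[C@@H](CCO[Si](c2ccccc2)(c2ccccc2)C(C)(C)C)OO1
A7 | alternative 3 | tert-butyl{[(3S,12E)-3-hydroperoxy-6,6-dimethoxydocos-12-en-10-yn-1-yl]oxy}diphenylsilane | CCCCCCCCC/C=C/C#CCCCC(OC)(OC)CC[C@@H](CCO[Si](c1ccccc1)(c1ccccc1)C(C)(C)C)OO
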